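The synthesis rests on cutting one bond of the bicyclo[2.2.1]heptane: the bond from the one-carbon CH2 bridge to the quaternary bridgehead that is shared with ring B and flanked by C(OH)(iPr). Without that bond and the hydroxyl, the cage relaxes to a plain fused cyclohexene (ring C). Its tetrasubstituted C=C carries the isopropyl group, and its CH2X arm lies para to the ring-fusion alkene carbon. Olefin-assisted solvolysis of the nosylate exploits this 1,4 relationship. In one operation it makes the bridge bond, both cyclopentane rings, the quaternary bridgehead and, by exo capture of water, the tertiary carbinol. The 6-6-6 precursor comes from (S)-Wieland–Miescher ketone by reductive alkylation, hydroacylation and McMurry closure.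

Key step: step 13

Remark: β is the decalin face that carries the angular methyl and α the opposite face; the two intermediates between hydroacylation and ester equilibration are carried as epimer mixtures at the ester-bearing CH, so that centre is left open in their SMILES; the temporary allylic carbinol from the Luche step is drawn as the expected major epimer.

Step 1
Reactants: 1 (S)-Wieland–Miescher ketone
Product: 2 hydroxy enone (isolated ketone reduced; OH β, equatorial, cis to the angular methyl)
Conditions: NaBH4 (0.3 equiv), EtOH, −10 °C
Reagents that add atoms: none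
Why: Chemoselective borohydride reduction, in which the isolated ketone is more electrophilic than the conjugated one and hydride enters anti to the angular methyl, so the new carbinol carries an equatorial OH cis to that methyl.

Step 2
Reactants: 2 hydroxy enone
Product: 3 silyl-protected hydroxy enone (TBS ether of 2)
Conditions: TBSCl, imidazole, DMAP (cat.), DMF, 40 °C
Reagents that add atoms: tert-butyldimethylsilyl chloride, CC(C)(C)[Si](C)(C)Cl
Why: Imidazole-promoted silylation of a secondary alcohol gives an ether that withstands base, dissolving metal, low-valent titanium and hydride, and no stereocentre is touched.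

Step 3
Reactants: 3 silyl-protected hydroxy enone
Product: 4 ene-dione (γ-CH2 of the enone turned into a second carbonyl)
Conditions: Rh2(cap)4 (cap = caprolactamate, 1 mol %), t-BuOOH (70 % aq.), K2CO3 (0.5 equiv), CH2Cl2, rt
Reagents that add atoms: tert-butyl hydroperoxide, CC(C)(C)OO
Why: Dirhodium-caprolactamate/hydroperoxide allylic oxidation, a known way from cyclic enones to ene-diones, attacks the only allylic CH2 of 3 and delivers the second carbonyl in a single operation without touching a stereocentre.

Step 4
Reactants: 4 ene-dione
Product: 5 keto allylic alcohol (the carbonyl flanked by CH= and CH2 reduced to the β, pseudo-equatorial alcohol; the other enone carbonyl intact)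
Conditions: NaBH4 (0.4 equiv), CeCl3·7H2O (1 equiv), MeOH/CH2Cl2, −78 °C
Reagents that add atoms: none
Why: Luche 1,2-reduction used as a redox mask, because, as in steroidal 4-ene-3,6-diones, the carbonyl between CH= and CH2 reacts before the one attached to the fully substituted alkene carbon, and axial hydride delivery should give mainly the β alcohol, a centre that is erased in step 6.

Step 5
Reactants: 5 keto allylic alcohol; 6 methyllithium
Product: 7 ene-diol (new tertiary carbinol: CH3 α, OH β axial; secondary allylic OH unchanged)
Conditions: MeLi (3 equiv), THF, −78 °C; H2O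
Reagents that add atoms: methyllithium (6), [Li]C
Why: 1,2-Addition of an organolithium to the remaining enone carbonyl (the first equivalent only deprotonates the alcohol), where the axial angular methyl, 1,3 to this carbonyl, shields the β face so that methyl enters from the α face and the tertiary OH ends β.

Step 6
Reactants: 7 ene-diol
Product: 8 γ-hydroxy-γ-methyl enone
Conditions: MnO2 (activated, excess), CH2Cl2, rt
Reagents that add atoms: none
Why: Manganese dioxide oxidises only the secondary allylic alcohol and restores the enone under neutral conditions, which avoids both acid-induced ionisation and the oxidative transposition that chromium reagents cause with tertiary allylic alcohols.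

Step 7
Reactants: 8 γ-hydroxy-γ-methyl enone; 9 methyl 2-(bromomethyl)acrylate
Product: 12 trans-decalone carrying the 2-(methoxycarbonyl)allyl side chain, via lithium alkoxide 10 (not isolated), via dilithium enolate alkoxide 11 (not isolated)
Conditions: n-BuLi (1.0 equiv), THF, −78 °C; Li (2.2 equiv), NH3(l)/THF, −78 °C, no alcohol co-acid; NH3 off, THF; added to 9 (1.5 equiv), −78 to −20 °C; aq. NH4Cl
Reagents that add atoms: methyl 2-(bromomethyl)acrylate (9), C=C(CBr)C(=O)OC
Why: Dissolving-metal reductive alkylation of an enone, in which the γ-oxygen held as an alkoxide is too poor a leaving group to be expelled, β-protonation occurs axially on the α face to set the trans ring fusion, and the regiodefined enolate 11 is alkylated at its only nucleophilic carbon from the α face because the β face is blocked by the axial methyl and axial OLi, the equatorial side chain also being the stable arrangement at this epimerisable carbon.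

Step 8
Reactants: 12 trans-decalone with acrylate side chain; 13 isobutyraldehyde
Product: 14 1,6-diketone ester (chain iPr-CO-CH2-CH(CO2Me)-CH2 on the decalone; both epimers at the ester-bearing CH)
Conditions: (n-Bu4N)4[W10O32] (2 mol %), 13 (5 equiv), MeCN (0.5 M), 390 nm LED, −10 °C, Ar
Reagents that add atoms: isobutyraldehyde (13), CC(C)C=O
Why: Decatungstate-photocatalysed hydroacylation (Giese-type addition), in which abstraction of the formyl hydrogen gives the nucleophilic isobutyryl radical that adds to the CH2 terminus of the acrylate, low temperature and high concentration holding back decarbonylation, while the new CH next to the ester forms without control and is corrected in step 10.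

Step 9
Reactants: 14 1,6-diketone ester
Product: 15 6-6-6 tricyclic ester with tetrasubstituted C=C(iPr) (both epimers at the ester-bearing CH)
Conditions: TiCl3(DME)1.5, Zn–Cu, DME, reflux, slow addition of 14 (high dilution)
Reagents that add atoms: none
Why: Intramolecular McMurry coupling of a 1,6-diketone closes ring C as the tetrasubstituted alkene, ketone–ketone coupling being much faster than any ketone–ester coupling, and no stereocentre is formed or lost.

Step 10
Reactants: 15 tricyclic ester (epimer mixture)
Product: 16 tricyclic ester with the ester α (equatorial on ring C)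
Conditions: NaOMe (0.5 equiv), MeOH, 50 °C; minor epimer separated and resubmitted
Reagents that add atoms: none
Why: Base-mediated epimerisation through the ester enolate, where the ring-fusion hydrogen is pseudo-axial on the β face of the ring C half-chair, so the equatorial position two carbons away lies on the α face and thermodynamic control places the ester there.

Step 11
Reactants: 16 tricyclic ester
Product: 17 primary alcohol (CH2OH α on ring C)
Conditions: LiAlH4, THF, 0 °C
Reagents that add atoms: none
Why: Hydride reduction of the ester to the primary alcohol leaves silyl ether, alkene and tertiary alcohol untouched and freezes the adjacent stereocentre, which is no longer epimerisable.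

Step 12
Reactants: 17 primary alcohol
Product: 18 cyclohex-3-enylmethyl nosylate
Conditions: 4-O2NC6H4SO2Cl (1.2 equiv), Et3N, DMAP (cat.), CH2Cl2, 0 °C
Reagents that add atoms: 4-nitrobenzenesulfonyl chloride, O=S(=O)(Cl)c1ccc(cc1)[N+](=O)[O-]
Why: Selective sulfonylation, since only the primary alcohol reacts at 0 °C while the axial tertiary alcohol is far too hindered, and the nosylate is a better nucleofuge than a tosylate yet still isolable.

Step 13
Reactants: 18 cyclohex-3-enylmethyl nosylate
Product: 20 tetracyclic norbornane diol silyl ether, via tertiary 2-norbornyl cation 19 (not isolated)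
Conditions: (CF3)2CHOH/H2O 9:1, 2,6-lutidine (1.5 equiv), 0.01 M, 60 °C
Reagents that add atoms: water, O
Why: Proposed new method: in buffered aqueous hexafluoroisopropanol, a strongly ionising but poorly nucleophilic medium, the primary nosylate does not ionise on its own; ring C tips from half-chair to boat, which swings the α-oriented CH2ONs arm over the alkene, and the tetrasubstituted C=C expels nosylate from the rear (exo-tet at CH2) to give tertiary cation 19, which water quenches. The closest known reaction type is the olefin-assisted (π-route) solvolysis of cycloalkenylalkyl arenesulfonates to 2-norbornyl products, supported for this ring size by the acid-induced closure of dihydrocarvone enol acetate to camphor; the label is needed because simple cyclohex-3-enylmethyl sulfonates show little assistance and a ring-fused tetrasubstituted alkene has not been tested. The single new C–C bond, from the CH2 to the ring-fusion alkene carbon para to the arm, closes two cyclopentanes at once, one 5-exo-trig (by way of the ring C CH2 and the ring-fusion CH) and one 5-endo-trig (by way of the other ring C CH2 and the isopropyl-bearing carbon), and turns ring C into the bicyclo[2.2.1]heptane. The quaternary bridgehead is dictated by the tether, since the arm fixed on the α face in step 10 can reach only that face, and the carbinol carbon by the exo preference of 2-norbornyl cations, water arriving on the side of the CH2 bridge so that OH is exo and isopropyl endo. Regioselectivity is secured by ring size (bonding to the isopropyl-bearing carbon would build a cyclobutane), and chemoselectivity by the electron-rich alkene, the β-branched primary carbon that resists direct solvent attack and the lutidine buffer that spares silyl ether and tertiary alcohols, while substrate that merely suffers displacement by water is alcohol 17 and can be re-nosylated. The cation must be trapped before a Wagner–Meerwein shift (which would expand ring B to seven members), a hydride shift from the isopropyl CH or proton loss, which is why about five molar water is present from the start.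

Step 14
Reactants: 20 tetracyclic norbornane diol silyl ether
Product: 21 tetracyclic triol (secondary OH β, equatorial)
Conditions: TBAF (5 equiv), THF, 60 °C
Reagents that add atoms: none
Why: Fluoride-mediated desilylation is chosen because the tertiary 2-norbornyl alcohol would ionise and rearrange in acid, and warming overcomes the hindrance of the silyl ether next to the quaternary carbon.

Step 15
Reactants: 21 tetracyclic triol
Product: 22 tetracyclic dihydroxy ketone
Conditions: (n-Pr4N)[RuO4] (5 mol %), NMO (1.5 equiv), 4 Å MS, CH2Cl2, rt
Reagents that add atoms: none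
Why: Ley–Griffith oxidation in a neutral medium, where the single secondary alcohol is the only oxidisable site and both tertiary alcohols are inert.

Step 16
Reactants: 22 tetracyclic dihydroxy ketone
Product: 23 hydrazone
Conditions: N2H4·H2O (20 equiv), Et3N, EtOH, 80 °C
Reagents that add atoms: hydrazine, NN
Why: Hydrazone formation with a large excess of hydrazine suppresses azine formation and, on heating, works for ketones next to a quaternary carbon.

Step 17
Reactants: 23 hydrazone
Product: 24 vinyl bromide
Conditions: NBS (2.2 equiv), 2-tert-butyl-1,1,3,3-tetramethylguanidine (4 equiv), CH2Cl2, 0 °C to rt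
Reagents that add atoms: N-bromosuccinimide, O=C1CCC(=O)N1Br
Why: Barton vinyl halide synthesis in its bromine version (oxidative bromination of the hydrazone with loss of N2, then base-induced elimination), and because one α-carbon is quaternary only one vinyl bromide can form.

Step 18
Reactants: 24 vinyl bromide
Product: 25 CNP0362628.1 (target)
Conditions: Mn(dpm)3 (dpm = dipivaloylmethanate, 15 mol %), PhSiH3 (2 equiv), t-BuOOH (2 equiv), i-PrOH, rt, Ar
Reagents that add atoms: none
Why: Metal-hydride hydrogen-atom-transfer hydrogenation, known to reduce alkenyl halides without hydrogenolysis, puts the first H atom on the CH= carbon and delivers the second to the bromine-bearing carbon axially from the α face, anti to the adjacent axial methyl, so that bromine ends equatorial (β), which is also the more stable arrangement.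

Compound list
1 | (S)-Wieland–Miescher ketone, (8aS)-8a-methyl-3,4,8,8a-tetrahydronaphthalene-1,6(2H,7H)-dione | O=C1C=C2CCCC(=O)[C@@]2(C)CC1 | starting material
2 | (4aS,5S)-5-hydroxy-4a-methyl-4,4a,5,6,7,8-hexahydronaphthalen-2(3H)-one (OH β, equatorial) | O=C1C=C2CCC[C@H](O)[C@@]2(C)CC1 | intermediate
3 | TBS ether of 2 | O=C1C=C2CCC[C@H](O[Si](C)(C)C(C)(C)C)[C@@]2(C)CC1 | intermediate
4 | ene-dione, (4aS,5S)-5-(TBSO)-4a-methyl-4,4a,6,7-tetrahydronaphthalene-2,8(3H,5H)-dione | O=C1C=C2C(=O)CC[C@H](O[Si](C)(C)C(C)(C)C)[C@@]2(C)CC1 | intermediate
5 | keto allylic alcohol: 4 with the C-2 carbonyl reduced to the β (pseudo-equatorial) alcohol | O[C@@H]1C=C2C(=O)CC[C@H](O[Si](C)(C)C(C)(C)C)[C@@]2(C)CC1 | intermediate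
6 | methyllithium | [Li]C | starting material
7 | ene-diol: 5 with C-8 turned into C(α-CH3)(β-OH) | O[C@@H]1C=C2[C@](C)(O)CC[C@H](O[Si](C)(C)C(C)(C)C)[C@@]2(C)CC1 | intermediate
8 | γ-hydroxy-γ-methyl enone (tertiary OH β axial, CH3 α) | O=C1C=C2[C@](C)(O)CC[C@H](O[Si](C)(C)C(C)(C)C)[C@@]2(C)CC1 | intermediate
9 | methyl 2-(bromomethyl)acrylate | C=C(CBr)C(=O)OC | starting material
10 | lithium alkoxide of 8 | O=C1C=C2[C@](C)(O[Li])CC[C@H](O[Si](C)(C)C(C)(C)C)[C@@]2(C)CC1 | intermediate
11 | dilithium enolate alkoxide (trans ring fusion, ring-fusion H α) | [Li]OC1=C[C@@H]2[C@](C)(O[Li])CC[C@H](O[Si](C)(C)C(C)(C)C)[C@@]2(C)CC1 | intermediate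
12 | trans-decalone with α (equatorial) 2-(methoxycarbonyl)allyl side chain next to the ring-fusion CH | C=C(C(=O)OC)C[C@H]1[C@@H]2[C@](C)(O)CC[C@H](O[Si](C)(C)C(C)(C)C)[C@@]2(C)CCC1=O | intermediate
13 | isobutyraldehyde | CC(C)C=O | starting material
14 | 1,6-diketone ester (both epimers at the ester-bearing CH) | CC(C)C(=O)CC(C(=O)OC)C[C@H]1[C@@H]2[C@](C)(O)CC[C@H](O[Si](C)(C)C(C)(C)C)[C@@]2(C)CCC1=O | intermediate
15 | 6-6-6 tricyclic ester with tetrasubstituted C=C(iPr) (both epimers at the ester-bearing CH) | CC(C)C1=C2CC[C@]3(C)[C@@H](O[Si](C)(C)C(C)(C)C)CC[C@@](C)(O)[C@H]3[C@@H]2CC(C(=O)OC)C1 | intermediate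
16 | tricyclic ester, CO2Me α (equatorial on ring C) | CC(C)C1=C2CC[C@]3(C)[C@@H](O[Si](C)(C)C(C)(C)C)CC[C@@](C)(O)[C@H]3[C@@H]2C[C@H](C(=O)OC)C1 | intermediate
17 | tricyclic primary alcohol, CH2OH α | CC(C)C1=C2CC[C@]3(C)[C@@H](O[Si](C)(C)C(C)(C)C)CC[C@@](C)(O)[C@H]3[C@@H]2C[C@H](CO)C1 | intermediate
18 | cyclohex-3-enylmethyl 4-nitrobenzenesulfonate | CC(C)C1=C2CC[C@]3(C)[C@@H](O[Si](C)(C)C(C)(C)C)CC[C@@](C)(O)[C@H]3[C@@H]2C[C@H](COS(=O)(=O)c2ccc(cc2)[N+](=O)[O-])C1 | intermediate
19 | tertiary 2-isopropyl-2-norbornyl cation | CC(C)[C+]1C[C@@H]2C[C@H]3[C@H]4[C@](C)(CC[C@@]31C2)[C@@H](O[Si](C)(C)C(C)(C)C)CC[C@@]4(C)O | intermediate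
20 | tetracyclic norbornane diol silyl ether (OH exo, iPr endo) | CC(C)[C@]1(O)C[C@@H]2C[C@H]3[C@H]4[C@](C)(CC[C@@]31C2)[C@@H](O[Si](C)(C)C(C)(C)C)CC[C@@]4(C)O | intermediate
21 | tetracyclic triol | CC(C)[C@]1(O)C[C@@H]2C[C@H]3[C@H]4[C@](C)(CC[C@@]31C2)[C@@H](O)CC[C@@]4(C)O | intermediate
22 | tetracyclic dihydroxy ketone | CC(C)[C@]1(O)C[C@@H]2C[C@H]3[C@H]4[C@](C)(CC[C@@]31C2)C(=O)CC[C@@]4(C)O | intermediate
23 | hydrazone of 22 (C=N geometry not specified) | CC(C)[C@]1(O)C[C@@H]2C[C@H]3[C@H]4[C@](C)(CC[C@@]31C2)C(=NN)CC[C@@]4(C)O | intermediate
24 | vinyl bromide | CC(C)[C@]1(O)C[C@@H]2C[C@H]3[C@H]4[C@](C)(CC[C@@]31C2)C(Br)=CC[C@@]4(C)O | intermediate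
25 | CNP0362628.1 (Br β, equatorial) | CC(C)[C@]1(O)C[C@@H]2C[C@H]3[C@H]4[C@](C)(CC[C@@]31C2)[C@@H](Br)CC[C@@]4(C)O | target

Total step count: 18. Longest linear sequence: 18 steps (1 to 25).

Steps most likely to fail

1. Step 13 (the labelled step).
- **What may go wrong:** The boat needed for participation may cost too much. Hydride-assisted ionisation or plain displacement by solvent would then outrun C–C bond formation. The cation may also shift or lose a proton before water arrives.
- **Fallback:** It uses known chemistry, sets out from 17 and returns at 20. The same bond is made from a much stronger electrophile. Alcohol 17 is oxidised with (n-Pr4N)[RuO4]/NMO to the ring C carbaldehyde F1. An acid-promoted Prins cyclisation–hydration (Sc(OTf)3, wet hexafluoroisopropanol, 0 °C to rt) follows. This is the reaction type that converts citronellal into p-menthane-3,8-diol. The alkene attacks the activated C=O and water ends the sequence, giving the bridge-hydroxylated tetracycle F2. Epimerisation of the aldehyde is harmless because only the α epimer can close, and the configuration of the bridge carbinol is irrelevant. Only this secondary alcohol reacts with 1,1'-thiocarbonyldiimidazole (DMAP, 1,2-dichloroethane, 80 °C), giving the imidazolylthiocarbonate F3. Barton–McCombie reduction (Bu3SnH, AIBN, toluene, 100 °C) then removes that oxygen and gives 20.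

2. Step 7.
- **What may go wrong:** C-alkylation of the crowded enolate in the reduction pot may be sluggish or unselective, through proton exchange, O-alkylation or consumption of the bromide by lithium amide.
- **Fallback:** It sets out from 8 and returns at 12. Reduction and C–C bond formation are separated by an isolable enol derivative. Compound 8 is reduced as in step 7 (through 10 and 11), but the pot is quenched with Me3SiCl/Et3N. This gives the bis(trimethylsilyl) enol ether F4, which can be purified and has the tertiary oxygen capped. Methyllithium 6 (1 equiv, THF, 0 °C) releases the amide-free lithium enolate F5. F5 is added to 9 at −78 °C to give the O-silylated alkylation product F6. Aqueous citric acid in THF removes the tertiary Me3Si group and gives 12.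

3. Step 8.
- **What may go wrong:** The secondary acyl radical may lose CO before it adds, or hydrogen may be abstracted from the substrate instead of the aldehyde.
- **Fallback:** It sets out from 12 and returns at 14, using polar instead of radical acyl-anion chemistry. Commercial 2-methyl-1-nitropropane adds to the acrylate of 12 under DBU catalysis (MeCN, rt, Michael addition) to give the γ-nitro ester F7. NaOMe in MeOH converts it into the sodium nitronate F8. Buffered aqueous TiCl3/NH4OAc turns F8 into the ketone (reductive Nef reaction), giving 14 as the same epimer mixture.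

Further compounds
F1 | step 13 | ring C carbaldehyde (CHO α) | CC(C)C1=C2CC[C@]3(C)[C@@H](O[Si](C)(C)C(C)(C)C)CC[C@@](C)(O)[C@H]3[C@@H]2C[C@H](C=O)C1
F2 | step 13 | bridge-hydroxylated tetracycle (20 with OH on the one-carbon bridge, that centre open) | CC(C)[C@]1(O)C[C@@H]2C[C@H]3[C@H]4[C@](C)(CC[C@@]31C2O)[C@@H](O[Si](C)(C)C(C)(C)C)CC[C@@]4(C)O
F3 | step 13 | imidazolylthiocarbonate of the bridge alcohol | CC(C)[C@]1(O)C[C@@H]2C[C@H]3[C@H]4[C@](C)(CC[C@@]31C2OC(=S)n5ccnc5)[C@@H](O[Si](C)(C)C(C)(C)C)CC[C@@]4(C)O
F4 | step 7 | bis(trimethylsilyl) enol ether (enol OSiMe3 and tertiary OSiMe3) | C[Si](C)(C)OC1=C[C@@H]2[C@](C)(O[Si](C)(C)C)CC[C@H](O[Si](C)(C)C(C)(C)C)[C@@]2(C)CC1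
F5 | step 7 | amide-free lithium enolate (tertiary OSiMe3) | [Li]OC1=C[C@@H]2[C@](C)(O[Si](C)(C)C)CC[C@H](O[Si](C)(C)C(C)(C)C)[C@@]2(C)CC1
F6 | step 7 | O-silylated alkylation product (12 with tertiary OSiMe3) | C=C(C(=O)OC)C[C@H]1[C@@H]2[C@](C)(O[Si](C)(C)C)CC[C@H](O[Si](C)(C)C(C)(C)C)[C@@]2(C)CCC1=O
F7 | step 8 | γ-nitro ester (nitro-bearing and ester-bearing CH open) | CC(C)C([N+](=O)[O-])CC(C(=O)OC)C[C@H]1[C@@H]2[C@](C)(O)CC[C@H](O[Si](C)(C)C(C)(C)C)[C@@]2(C)CCC1=O
F8 | step 8 | sodium nitronate of F7 | [Na+].CC(C)C(=[N+]([O-])[O-])CC(C(=O)OC)C[C@H]1[C@@H]2[C@](C)(O)CC[C@H](O[Si](C)(C)C(C)(C)C)[C@@]2(C)CCC1=O
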